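## Retrosynthetic overview

1. The target comes from one-pot acid removal of the C15 silyl ether and C14 dimethyl acetal of the ten-membered carbocycle. That ring is closed last, at C9–C10, by an intramolecular Nozaki–Hiyama–Kishi reaction of an α-acyloxy aldehyde with a (Z)-2-iodoenal acetal (sets C9).
2. The trans α-methylene-γ-butyrolactone (C6, C7) comes from translactonisation of an α-methylene-δ-lactone. That δ-lactone is made in the key C6–C7 bond formation: an electrochemical, chromium-catalysed allylation of an achiral (2E)-enal by a chiral 3-(bromomethyl)-5-acyloxy-5,6-dihydropyran-2-one, which relays C8 to C7 and C6 and then releases C9 as a primary alcohol.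
3. The bromolactone (C7–C9, C11–C13, ester already on O8) comes from D-xylal and (R)-2-methylbutanoic acid by esterification, oxidative Ferrier rearrangement, Morita–Baylis–Hillman hydroxymethylation and bromination.
4. The enal arm (C1–C6, C10, C14, C15) comes from 4-silyloxybut-2-yn-1-ol by hydroalumination–iodination, Negishi coupling, cross-metathesis, α-iodination, acetalisation and MnO2 oxidation.
5. Ring order: six-membered lactone (from the sugar), then γ-lactone (by translactonisation), then ten-membered carbocycle.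

Assumption: 4-[(tert-butyldimethylsilyl)oxy]but-2-yn-1-ol, but-3-enylzinc bromide solution, D-xylal and (R)-2-methylbutanoic acid are taken as purchasable; positions are cited in germacrane numbering (C1–C15); TBS = tert-butyldimethylsilyl.

## Route

Step 1
Reactants: 1 4-[(TBS)oxy]but-2-yn-1-ol
Product: 3 (2Z)-4-[(TBS)oxy]-3-iodobut-2-en-1-ol, via cyclic alkenylalanate 2 (not isolated)
Conditions: NaAlH2(OCH2CH2OMe)2 (1.5 equiv), THF, 0 °C; then I2, THF, −78 → 0 °C
Reagents that add atoms: iodine, II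
Why: Alkoxide-directed trans-hydroalumination of the propargylic alcohol puts aluminium on the distal alkyne carbon cis to the carbinol (five-membered alanate), and iodinolysis with retention gives the (Z)-vinyl iodide that fixes the later C4=C5 geometry (Corey-type hydroalumination–iodination).

Step 2
Reactants: 3 (2Z)-4-[(TBS)oxy]-3-iodobut-2-en-1-ol; 4 but-3-en-1-ylzinc bromide
Product: 5 (2E)-3-{[(TBS)oxy]methyl}hepta-2,6-dien-1-ol
Conditions: organozinc reagent (0.5 M in THF, 3 equiv), PdCl2(dppf) (5 mol %), THF, 23 → 45 °C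
Reagents that add atoms: none
Why: Negishi coupling of the vinyl iodide with the primary alkylzinc reagent proceeds with retention of alkene geometry, so C3 ends up cis to C6, and it tolerates the free alcohol and the silyl ether.

Step 3
Reactants: 5 (2E)-3-{[(TBS)oxy]methyl}hepta-2,6-dien-1-ol; 6 (2E)-but-2-enal
Product: 7 (2E,6E)-6-{[(TBS)oxy]methyl}-8-hydroxyocta-2,6-dienal
Conditions: crotonaldehyde (5 equiv), second-generation Hoveyda–Grubbs catalyst RuCl2(H2IMes)(=CH-C6H4-2-OiPr) (3 mol %), CH2Cl2, 40 °C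
Reagents that add atoms: none
Why: Olefin cross-metathesis of the terminal alkene with excess crotonaldehyde is E-selective and cannot engage the trisubstituted alkene.

Step 4
Reactants: 7 (2E,6E)-6-{[(TBS)oxy]methyl}-8-hydroxyocta-2,6-dienal
Product: 8 (2Z,6E)-6-{[(TBS)oxy]methyl}-8-hydroxy-2-iodoocta-2,6-dienal
Conditions: I2 (1.5 equiv), DMAP (20 mol %), K2CO3 (1.2 equiv), THF/H2O (1:1), 23 °C
Reagents that add atoms: iodine, II
Why: Amine-catalysed α-iodination of the enal (conjugate addition of DMAP, iodination of the enolate, elimination) gives the thermodynamically preferred (Z)-2-iodoenal, the hindered trisubstituted alkene being inert.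

Step 5
Reactants: 8 (2Z,6E)-6-{[(TBS)oxy]methyl}-8-hydroxy-2-iodoocta-2,6-dienal
Product: 9 (2E,6Z)-3-{[(TBS)oxy]methyl}-7-iodo-8,8-dimethoxyocta-2,6-dien-1-ol
Conditions: HC(OMe)3 (5 equiv), CeCl3·7H2O (10 mol %), MeOH, 23 °C
Reagents that add atoms: trimethyl orthoformate, COC(OC)OC
Why: Lewis-acid-catalysed acetalisation masks C14 as the dimethyl acetal so that each later organochromium step meets a single aldehyde, under conditions that spare the silyl ether and the vinyl iodide.

Step 6
Reactants: 9 (2E,6Z)-3-{[(TBS)oxy]methyl}-7-iodo-8,8-dimethoxyocta-2,6-dien-1-ol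
Product: 10 (2E,6Z)-3-{[(TBS)oxy]methyl}-7-iodo-8,8-dimethoxyocta-2,6-dienal
Conditions: MnO2 (15 equiv), CH2Cl2, 23 °C
Reagents that add atoms: none
Why: MnO2 oxidises the primary allylic alcohol to the enal chemoselectively and without alkene isomerisation.

Step 7
Reactants: 11 D-xylal; 12 (2R)-2-methylbutanoic acid (2.2 equiv)
Product: 13 3,4-di-O-[(2R)-2-methylbutanoyl]-D-xylal
Conditions: DCC (2.4 equiv), DMAP (10 mol %), CH2Cl2, 0 → 23 °C
Reagents that add atoms: none
Why: Steglich esterification acylates both glycal hydroxyls under neutral conditions that preserve the enol ether and the α-stereocenter of the bought acid.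

Step 8
Reactants: 13 3,4-di-O-[(2R)-2-methylbutanoyl]-D-xylal
Product: 14 (5S)-5-{[(2R)-2-methylbutanoyl]oxy}-5,6-dihydro-2H-pyran-2-one
Conditions: mCPBA (1.2 equiv), BF3·OEt2 (0.3 equiv), CH2Cl2, −20 °C
Reagents that add atoms: 3-chloroperoxybenzoic acid (mCPBA), OOC(=O)c1cccc(Cl)c1
Why: Oxidative Ferrier rearrangement: BF3 ionises the allylic C3 ester, the peracid adds at the anomeric carbon and the perester fragments to the 2,3-unsaturated δ-lactone, leaving the remaining ester-bearing stereocenter (future C8, from D-xylose) untouched.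

Step 9
Reactants: 14 (5S)-5-{[(2R)-2-methylbutanoyl]oxy}-5,6-dihydro-2H-pyran-2-one; 15 formaldehyde
Product: 16 (5S)-3-(hydroxymethyl)-5-{[(2R)-2-methylbutanoyl]oxy}-5,6-dihydro-2H-pyran-2-one
Conditions: formalin (37 % aq. CH2O, threefold excess), DMAP (20 mol %), THF/H2O, 23 °C
Reagents that add atoms: none
Why: Morita–Baylis–Hillman reaction: DMAP adds reversibly to the β-carbon, the enolate adds to formaldehyde and loss of the amine restores the enoate, so the whole of CH2O is taken up in a pure addition that gives only 16 and the regenerated catalyst (future C13 installed, no new stereocenter).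

Step 10
Reactants: 16 (5S)-3-(hydroxymethyl)-5-{[(2R)-2-methylbutanoyl]oxy}-5,6-dihydro-2H-pyran-2-one
Product: 17 (5S)-3-(bromomethyl)-5-{[(2R)-2-methylbutanoyl]oxy}-5,6-dihydro-2H-pyran-2-one
Conditions: PBr3 (0.45 equiv), Et2O, −10 → 0 °C
Reagents that add atoms: phosphorus tribromide, BrP(Br)Br
Why: The primary allylic alcohol is converted into the bromide by PBr3 (SN2 on the alkyl phosphite), the conjugated endocyclic alkene being the thermodynamic position.

Step 11
Reactants: 10 (2E,6Z)-3-{[(TBS)oxy]methyl}-7-iodo-8,8-dimethoxyocta-2,6-dienal; 17 (5S)-3-(bromomethyl)-5-{[(2R)-2-methylbutanoyl]oxy}-5,6-dihydro-2H-pyran-2-one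
Product: 19 (4S,5R)-5-[(1E,5Z)-2-{[(TBS)oxy]methyl}-6-iodo-7,7-dimethoxyhepta-1,5-dien-1-yl]-4-[(1S)-2-hydroxy-1-{[(2R)-2-methylbutanoyl]oxy}ethyl]-3-methylideneoxolan-2-one, via delta-lactone carbinol 18 (not isolated)
Conditions: bromolactone (1.3 equiv) added over 4 h, CrCl2 (20 mol %), Bu4NBr (0.1 M), DMF, Al anode/graphite cathode (nickel-free), undivided cell, 4 mA (2.5 F/mol), 23 °C; aq. citric acid work-up; then PPTS (20 mol %), CH2Cl2, 23 °C
Reagents that add atoms: none
Why: Proposed new method: cathodically regenerated divalent chromium inserts into the allylic C–Br bond of 17 (the vinyl iodide of 10 is inert without nickel) to give a trivalent allylchromium bound at the exocyclic CH2, which adds to the enal through a closed Zimmerman–Traxler chair at the ring carbon on the face anti to the neighbouring pseudoaxial C5 ester (sets C7) and, because the ring locks the allyl unit in the E geometry, with anti topicity (sets C6), aluminium ions from the anode releasing the alkoxide so that chromium turns over, and mild acid then lets the new hydroxyl open the α-methylene-δ-lactone to the less strained trans α-methylene-γ-butyrolactone, freeing the primary C9 alcohol with the O8 ester already in place; the closest known chemistry is the chromium- or zinc-mediated Barbier allylation of aldehydes with 3-(bromomethyl)furan-2(5H)-ones followed by translactonisation, together with the chromium-catalysed electroreductive Nozaki–Hiyama–Kishi coupling.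

Step 12
Reactants: 19 (4S,5R)-5-[(1E,5Z)-2-{[(TBS)oxy]methyl}-6-iodo-7,7-dimethoxyhepta-1,5-dien-1-yl]-4-[(1S)-2-hydroxy-1-{[(2R)-2-methylbutanoyl]oxy}ethyl]-3-methylideneoxolan-2-one
Product: 20 (4S,5R)-5-[(1E,5Z)-2-{[(TBS)oxy]methyl}-6-iodo-7,7-dimethoxyhepta-1,5-dien-1-yl]-4-[(1S)-1-{[(2R)-2-methylbutanoyl]oxy}-2-oxoethyl]-3-methylideneoxolan-2-one
Conditions: Dess–Martin periodinane (1.3 equiv), CH2Cl2, 0 → 23 °C
Reagents that add atoms: none
Why: Dess–Martin oxidation converts the primary alcohol into the α-acyloxy aldehyde under non-basic conditions that avoid O8→O9 acyl migration and epimerisation at C8.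

Step 13
Reactants: 20 (4S,5R)-5-[(1E,5Z)-2-{[(TBS)oxy]methyl}-6-iodo-7,7-dimethoxyhepta-1,5-dien-1-yl]-4-[(1S)-1-{[(2R)-2-methylbutanoyl]oxy}-2-oxoethyl]-3-methylideneoxolan-2-one
Product: 21 (1(10)E,4E,6R,7S,8S,9S)-15-[(TBS)oxy]-9-hydroxy-14,14-dimethoxy-8-{[(2R)-2-methylbutanoyl]oxy}germacra-1(10),4,11(13)-trien-12,6-olide
Conditions: CrCl2 (10 equiv), NiCl2 (0.1 equiv), DMSO/THF (3:1), 0.002 M, 23 °C
Reagents that add atoms: none
Why: Intramolecular Nozaki–Hiyama–Kishi reaction at high dilution: zerovalent nickel inserts into the vinyl iodide, the alkenyl group passes to trivalent chromium and adds to the aldehyde, and C9 is set because in the ring-closing transition state C7–C8–C9–C10 must be gauche, the C8 ester oxygen lies anti to the forming bond (polar Felkin–Anh) and the chromium-bound aldehyde oxygen points away from the ring, which delivers the 9S (8,9-trans) carbinol.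

Step 14
Reactants: 21 (1(10)E,4E,6R,7S,8S,9S)-15-[(TBS)oxy]-9-hydroxy-14,14-dimethoxy-8-{[(2R)-2-methylbutanoyl]oxy}germacra-1(10),4,11(13)-trien-12,6-olide
Product: 22 (1(10)E,4E,6R,7S,8S,9S)-9,15-dihydroxy-8-{[(2R)-2-methylbutanoyl]oxy}-14-oxogermacra-1(10),4,11(13)-trien-12,6-olide (CNP0331447.8)
Conditions: 48 % aq. HF, MeCN, 0 °C
Reagents that add atoms: water, O
Why: Aqueous HF cleaves the primary silyl ether and hydrolyses the allylic dimethyl acetal in one operation, leaving the lactone, the ester and all stereocenters untouched.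

## Compound list

1 | 4-[(tert-butyldimethylsilyl)oxy]but-2-yn-1-ol | CC(C)(C)[Si](C)(C)OCC#CCO | starting material
2 | cyclic alkenylalanate, sodium 3-{[(tert-butyldimethylsilyl)oxy]methyl}-2,2-bis(2-methoxyethoxy)-2,5-dihydro-1,2-oxaluminol-2-uide | [Na+].COCCO[Al-]1(OCCOC)OCC=C1CO[Si](C)(C)C(C)(C)C | intermediate
3 | (2Z)-4-[(tert-butyldimethylsilyl)oxy]-3-iodobut-2-en-1-ol | OC/C=C(/CO[Si](C)(C)C(C)(C)C)I | intermediate
4 | but-3-en-1-ylzinc bromide | C=CCC[Zn]Br | starting material
5 | (2E)-3-{[(tert-butyldimethylsilyl)oxy]methyl}hepta-2,6-dien-1-ol | OC/C=C(/CO[Si](C)(C)C(C)(C)C)CCC=C | intermediate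
6 | (2E)-but-2-enal (crotonaldehyde) | C/C=C/C=O | starting material
7 | (2E,6E)-6-{[(tert-butyldimethylsilyl)oxy]methyl}-8-hydroxyocta-2,6-dienal | OC/C=C(/CO[Si](C)(C)C(C)(C)C)CC/C=C/C=O | intermediate
8 | (2Z,6E)-6-{[(tert-butyldimethylsilyl)oxy]methyl}-8-hydroxy-2-iodoocta-2,6-dienal | OC/C=C(/CO[Si](C)(C)C(C)(C)C)CC/C=C(/C=O)I | intermediate
9 | (2E,6Z)-3-{[(tert-butyldimethylsilyl)oxy]methyl}-7-iodo-8,8-dimethoxyocta-2,6-dien-1-ol | OC/C=C(/CO[Si](C)(C)C(C)(C)C)CC/C=C(/C(OC)OC)I | intermediate
10 | (2E,6Z)-3-{[(tert-butyldimethylsilyl)oxy]methyl}-7-iodo-8,8-dimethoxyocta-2,6-dienal | O=C/C=C(/CO[Si](C)(C)C(C)(C)C)CC/C=C(/C(OC)OC)I | intermediate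
11 | D-xylal, (3R,4R)-3,4-dihydro-2H-pyran-3,4-diol | O1C=C[C@@H](O)[C@H](O)C1 | starting material
12 | (2R)-2-methylbutanoic acid | OC(=O)[C@H](C)CC | starting material
13 | 3,4-di-O-[(2R)-2-methylbutanoyl]-D-xylal, (3R,4R)-3,4-dihydro-2H-pyran-3,4-diyl bis[(2R)-2-methylbutanoate] | O1C=C[C@@H](OC(=O)[C@H](C)CC)[C@H](OC(=O)[C@H](C)CC)C1 | intermediate
14 | (5S)-5-{[(2R)-2-methylbutanoyl]oxy}-5,6-dihydro-2H-pyran-2-one | O=C1C=C[C@H](OC(=O)[C@H](C)CC)CO1 | intermediate
15 | formaldehyde | C=O | starting material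
16 | (5S)-3-(hydroxymethyl)-5-{[(2R)-2-methylbutanoyl]oxy}-5,6-dihydro-2H-pyran-2-one | O=C1C(CO)=C[C@H](OC(=O)[C@H](C)CC)CO1 | intermediate
17 | (5S)-3-(bromomethyl)-5-{[(2R)-2-methylbutanoyl]oxy}-5,6-dihydro-2H-pyran-2-one | O=C1C(CBr)=C[C@H](OC(=O)[C@H](C)CC)CO1 | intermediate
18 | (4S,5S)-4-[(1R,2E,6Z)-3-{[(tert-butyldimethylsilyl)oxy]methyl}-1-hydroxy-7-iodo-8,8-dimethoxyocta-2,6-dien-1-yl]-3-methylidene-5-{[(2R)-2-methylbutanoyl]oxy}oxan-2-one | C=C1C(=O)OC[C@@H](OC(=O)[C@H](C)CC)[C@@H]1[C@H](O)/C=C(/CO[Si](C)(C)C(C)(C)C)CC/C=C(/C(OC)OC)I | intermediate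
19 | (4S,5R)-5-[(1E,5Z)-2-{[(tert-butyldimethylsilyl)oxy]methyl}-6-iodo-7,7-dimethoxyhepta-1,5-dien-1-yl]-4-[(1S)-2-hydroxy-1-{[(2R)-2-methylbutanoyl]oxy}ethyl]-3-methylideneoxolan-2-one | C=C1C(=O)O[C@H](/C=C(/CO[Si](C)(C)C(C)(C)C)CC/C=C(/C(OC)OC)I)[C@H]1[C@H](OC(=O)[C@H](C)CC)CO | intermediate
20 | (4S,5R)-5-[(1E,5Z)-2-{[(tert-butyldimethylsilyl)oxy]methyl}-6-iodo-7,7-dimethoxyhepta-1,5-dien-1-yl]-4-[(1S)-1-{[(2R)-2-methylbutanoyl]oxy}-2-oxoethyl]-3-methylideneoxolan-2-one | C=C1C(=O)O[C@H](/C=C(/CO[Si](C)(C)C(C)(C)C)CC/C=C(/C(OC)OC)I)[C@H]1[C@H](OC(=O)[C@H](C)CC)C=O | intermediate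
21 | (1(10)E,4E,6R,7S,8S,9S)-15-[(tert-butyldimethylsilyl)oxy]-9-hydroxy-14,14-dimethoxy-8-{[(2R)-2-methylbutanoyl]oxy}germacra-1(10),4,11(13)-trien-12,6-olide (both ring alkenes ring-cis, trans-fused lactone) | C=C1C(=O)O[C@@H]2/C=C(/CO[Si](C)(C)C(C)(C)C)CC/C=C(/C(OC)OC)[C@H](O)[C@@H](OC(=O)[C@H](C)CC)[C@@H]12 | intermediate
22 | (1(10)E,4E,6R,7S,8S,9S)-9,15-dihydroxy-8-{[(2R)-2-methylbutanoyl]oxy}-14-oxogermacra-1(10),4,11(13)-trien-12,6-olide, CNP0331447.8 | C=C1C(=O)O[C@@H]2/C=C(/CO)CC/C=C(/C=O)[C@H](O)[C@@H](OC(=O)[C@H](C)CC)[C@@H]12 | target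

## Step count and risks

Total: 14 steps. Longest linear sequence: 10 steps (steps 1–6, then 11–14); the bromolactone 17 is made in 4 steps (7–10) and joined at step 11. Stereocenters: C8 comes from D-xylal, the ester α-carbon from acid 12, C6 and C7 are set in step 11 and C9 in step 13, all under control of C8.

The three steps most likely to fail:

Step 11 (the proposed electrochemical relay allylation). The allylmetal could lose the C5 carboxylate by 1,4-elimination, chromium turnover at the electrode could be poor, or the acyl group could wander once C9–OH is free. The fallback sets out from bromide 17 and aldehyde 10 and comes back at lactone 19, using only established reaction types. Bromide 17 is borylated with B2pin2 and catalytic Pd2(dba)3 in DMSO (Miyaura-type allylic borylation) to the allylic pinacol boronate (5S)-3-[(4,4,5,5-tetramethyl-1,3,2-dioxaborolan-2-yl)methyl]-5-{[(2R)-2-methylbutanoyl]oxy}-5,6-dihydro-2H-pyran-2-one F1, an isolable reagent that cannot eliminate. Allylboration of 10 (toluene, 80 °C, Sc(OTf)3 if needed) passes through the same closed chair with the same facial bias, and PPTS in CH2Cl2 then cleaves the borate and effects the translactonisation to 19.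

Step 13 (ten-membered ring closure). Oligomerisation is possible, and the acyclic Felkin preference at C9 opposes the ring-based argument, so the C9 epimer may dominate.

Step 9 (hydroxymethylation of the γ-acyloxy enelactone). The basic, nucleophilic catalyst can racemise C5 through the dienolate or degrade the lactone. The fallback sets out from 14 and comes back at 16, replacing the amine-catalysed aldol by a cross-coupling. Johnson α-iodination (I2, pyridine, CH2Cl2, 0 °C) gives (5S)-3-iodo-5-{[(2R)-2-methylbutanoyl]oxy}-5,6-dihydro-2H-pyran-2-one F2, and Stille coupling with (tributylstannyl)methanol (Pd(PPh3)4, CuI, dioxane, 80 °C) delivers 16.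

Further compounds

F1 | step 11 | (5S)-3-[(4,4,5,5-tetramethyl-1,3,2-dioxaborolan-2-yl)methyl]-5-{[(2R)-2-methylbutanoyl]oxy}-5,6-dihydro-2H-pyran-2-one | O=C1C(CB2OC(C)(C)C(C)(C)O2)=C[C@H](OC(=O)[C@H](C)CC)CO1
F2 | step 9 | (5S)-3-iodo-5-{[(2R)-2-methylbutanoyl]oxy}-5,6-dihydro-2H-pyran-2-one | O=C1C(I)=C[C@H](OC(=O)[C@H](C)CC)CO1
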